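**Plan**
- Retrosynthesis: the three O-benzyl groups are removed first; ring C of the flavonol (Algar–Flynn–Oyamada) and the chalcone C=C (Claisen–Schmidt) are then cut to a phloroacetophenone dibenzyl ether and a 1,4-benzodioxane-6-carbaldehyde. In that aldehyde the bond O-4–C-3 (ring oxygen meta to CHO to the CH2OH-bearing carbon) is cut, then O-1–C-2 (oxygen para to CHO to the benzylic carbon).
- Enabling feature: C-2, C-3 and the exocyclic CH2OH carbon of the dioxane ring form a three-carbon chain with one oxygen on each carbon (benzylic aryl ether, ring aryl ether, primary alcohol). This is a 3-aryl epichlorohydrin after two oxirane openings. The two oxygens of the catechol ring (ring B) differ in acidity because only one is para to the carbonyl carbon.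
- Forward order: (E)-cinnamyl alcohol, Sharpless epoxide, epoxy chloride; a one-flask union with unprotected 3,4-dihydroxybenzaldehyde builds the dioxane ring (O-1–C-2 first, ring closure at O-4–C-3 last); then chalcone, flavonol ring C, debenzylation.
- Stereochemistry: both centres come from the Sharpless epoxidation with L-(+)-diisopropyl tartrate. The benzylic centre is inverted once (S to R); the other is retained on oxirane transposition and inverted on ring closure, which gives the trans (2R,3R) ring.

Key step: step 5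

Remark: the SMILES encodes the trans (2R,3R) benzodioxane, and 1-[2,4-bis(benzyloxy)-6-hydroxyphenyl]ethan-1-one is taken as a purchasable compound.

**Route**

Step 1
Reactants: 1 4-(benzyloxy)-3-methoxybenzaldehyde; 2 triethyl phosphonoacetate
Product: 3 ethyl (E)-3-[4-(benzyloxy)-3-methoxyphenyl]prop-2-enoate
Conditions: NaH, THF, 0 °C to rt
Reagents that add atoms: none
Why: Horner–Wadsworth–Emmons olefination of the aryl aldehyde with the sodium phosphonate anion should give the conjugated ester with the (E) double bond, because the stabilized anion adds reversibly and the anti oxaphosphetane eliminates fastest.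

Step 2
Reactants: 3 ethyl (E)-3-[4-(benzyloxy)-3-methoxyphenyl]prop-2-enoate
Product: 4 (E)-3-[4-(benzyloxy)-3-methoxyphenyl]prop-2-en-1-ol
Conditions: iBu2AlH, CH2Cl2, −78 °C; aq. KNaC4H4O6 work-up
Reagents that add atoms: none
Why: Ester reduction with diisobutylaluminium hydride at low temperature proceeds by 1,2-hydride delivery to the conjugated ester and should give the allylic alcohol without touching the double bond or the benzyl ether.

Step 3
Reactants: 4 (E)-3-[4-(benzyloxy)-3-methoxyphenyl]prop-2-en-1-ol
Product: 5 [(2S,3S)-3-[4-(benzyloxy)-3-methoxyphenyl]oxiran-2-yl]methanol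
Conditions: Ti(OiPr)4 (10 mol %), L-(+)-diisopropyl tartrate (14 mol %), t-BuOOH, 4 Å MS, CH2Cl2, −25 °C; NaOH/brine work-up
Reagents that add atoms: tert-butyl hydroperoxide CC(C)(C)OO
Why: Sharpless asymmetric epoxidation of the (E)-allylic alcohol with the titanium–L-(+)-tartrate catalyst delivers the oxygen to one face of the alkene and so sets both stereocentres as (2S,3S) by reagent control, while the catalytic loading, the sieves and the basic work-up spare the acid-sensitive electron-rich aryl oxirane.

Step 4
Reactants: 5 [(2S,3S)-3-[4-(benzyloxy)-3-methoxyphenyl]oxiran-2-yl]methanol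
Product: 6 (2R,3S)-2-(chloromethyl)-3-[4-(benzyloxy)-3-methoxyphenyl]oxirane
Conditions: PPh3, CCl4, NaHCO3, CH2Cl2, 40 °C
Reagents that add atoms: carbon tetrachloride ClC(Cl)(Cl)Cl
Why: Appel chlorination activates only the primary hydroxyl as its alkoxyphosphonium ion, which chloride displaces at the CH2 carbon, so neither oxirane carbon is touched (the C-2 descriptor changes from S to R only because CH2Cl now outranks the ring carbon) and NaHCO3 keeps the medium free of acid.

Step 5
Reactants: 6 (2R,3S)-2-(chloromethyl)-3-[4-(benzyloxy)-3-methoxyphenyl]oxirane; 7 3,4-dihydroxybenzaldehyde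
Product: 10 (2R,3R)-2-[4-(benzyloxy)-3-methoxyphenyl]-3-(hydroxymethyl)-2,3-dihydro-1,4-benzodioxine-6-carbaldehyde, via aryloxy chlorohydrin 8 (not isolated), via transposed oxirane 9 (not isolated)
Conditions: K2CO3 (1.1 equiv), DMF, 55 °C; then K2CO3 (0.5 equiv), MeOH, 50 °C
Reagents that add atoms: none
Why: Proposed new method: the potassium 4-phenoxide of 7 should open the oxirane of 6 at its benzylic carbon by SN2 with inversion to give chlorohydrin 8, the alkoxide of 8 closes 3-exo-tet onto the CH2Cl carbon to the transposed oxirane 9 with retention at the carbinol carbon, and the neighbouring 3-phenoxide then opens 9 at its inner carbon in a 6-exo-tet closure that forms the O-4–C-3 bond of the dioxane ring with inversion and frees the CH2OH group. The closest known reaction type is the base-mediated annulation of catechols with epichlorohydrin to 2-(hydroxymethyl)-1,4-benzodioxanes, which runs through the same three events; what is new is a 3-aryl epichlorohydrin that must be attacked first at its substituted benzylic carbon, so that a trans-2-aryl-3-(hydroxymethyl) ring is made as one enantiomer. Both stereocentres are relayed from the Sharpless oxirane by stereospecific SN2 steps: C-2 (aryl) by one inversion (S to R) and C-3 (CH2OH) by retention then inversion, which can only give the trans (2R,3R) ring. The step needs the first attack to come from the oxygen para to the formyl group, which the use of about one equivalent of base secures because only this more acidic hydroxyl is ionized; it needs attack at the benzylic oxirane carbon instead of CH2Cl, which the electron-rich aryl group and the poor leaving-group ability of chloride in an intermolecular SN2 reaction secure, as in epichlorohydrin itself. It needs 6-exo instead of 7-membered closure, which the methanol of the second stage supports by letting 8 close to 9 faster than the phenoxide can displace chloride directly, and 6-exo opening of such aryloxymethyl oxiranes is the normal course.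

Step 6
Reactants: 10 (2R,3R)-2-[4-(benzyloxy)-3-methoxyphenyl]-3-(hydroxymethyl)-2,3-dihydro-1,4-benzodioxine-6-carbaldehyde; 11 1-[2,4-bis(benzyloxy)-6-hydroxyphenyl]ethan-1-one
Product: 12 (E)-1-[2,4-bis(benzyloxy)-6-hydroxyphenyl]-3-{(2R,3R)-2-[4-(benzyloxy)-3-methoxyphenyl]-3-(hydroxymethyl)-2,3-dihydro-1,4-benzodioxin-6-yl}prop-2-en-1-one
Conditions: KOH (50 % aq.), EtOH, rt
Reagents that add atoms: none
Why: Claisen–Schmidt aldol condensation of the ketone enolate of 11 with the non-enolizable aldehyde 10 and E1cB loss of water should give the (E)-chalcone, and the two stereocentres, which carry no acidic hydrogen and cannot open to a quinone methide while the phenol is benzylated, are not at risk.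

Step 7
Reactants: 12 (E)-1-[2,4-bis(benzyloxy)-6-hydroxyphenyl]-3-{(2R,3R)-2-[4-(benzyloxy)-3-methoxyphenyl]-3-(hydroxymethyl)-2,3-dihydro-1,4-benzodioxin-6-yl}prop-2-en-1-one
Product: 13 5,7-bis(benzyloxy)-2-{(2R,3R)-2-[4-(benzyloxy)-3-methoxyphenyl]-3-(hydroxymethyl)-2,3-dihydro-1,4-benzodioxin-6-yl}-3-hydroxy-4H-chromen-4-one
Conditions: H2O2 (30 % aq.), NaOH (2 M aq.), MeOH/THF, 0 °C to rt
Reagents that add atoms: hydrogen peroxide OO
Why: Algar–Flynn–Oyamada reaction, in which alkaline hydrogen peroxide oxidizes the 2'-hydroxychalcone at the enone, the phenoxide closes ring C in the 6-membered mode and the 3-hydroxyflavanone formed is oxidized further in the same flask to the flavonol.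

Step 8
Reactants: 13 5,7-bis(benzyloxy)-2-{(2R,3R)-2-[4-(benzyloxy)-3-methoxyphenyl]-3-(hydroxymethyl)-2,3-dihydro-1,4-benzodioxin-6-yl}-3-hydroxy-4H-chromen-4-one
Product: 14 3,5,7-trihydroxy-2-[(2R,3R)-2-(4-hydroxy-3-methoxyphenyl)-3-(hydroxymethyl)-2,3-dihydro-1,4-benzodioxin-6-yl]-4H-chromen-4-one (CNP0110568.1)
Conditions: H2 (1 atm), Pd/C (10 %), EtOAc/MeOH, rt
Reagents that add atoms: none
Why: Catalytic hydrogenolysis of the three primary benzyl aryl ethers over Pd/C at atmospheric pressure should be much faster than cleavage of the cyclic secondary benzylic C–O bond of the dioxane ring or reduction of the flavonol double bond, so the stereocentres and ring C survive if the reaction is stopped after three equivalents of hydrogen.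

**Compound list**
1 | 4-(benzyloxy)-3-methoxybenzaldehyde | COc1cc(C=O)ccc1OCc1ccccc1 | starting material
2 | triethyl phosphonoacetate | CCOC(=O)CP(=O)(OCC)OCC | starting material
3 | ethyl (E)-3-[4-(benzyloxy)-3-methoxyphenyl]prop-2-enoate | CCOC(=O)/C=C/c1ccc(OCc2ccccc2)c(OC)c1 | intermediate
4 | (E)-3-[4-(benzyloxy)-3-methoxyphenyl]prop-2-en-1-ol | OC/C=C/c1ccc(OCc2ccccc2)c(OC)c1 | intermediate
5 | [(2S,3S)-3-[4-(benzyloxy)-3-methoxyphenyl]oxiran-2-yl]methanol | OC[C@@H]1O[C@H]1c1ccc(OCc2ccccc2)c(OC)c1 | intermediate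
6 | (2R,3S)-2-(chloromethyl)-3-[4-(benzyloxy)-3-methoxyphenyl]oxirane | ClC[C@@H]1O[C@H]1c1ccc(OCc2ccccc2)c(OC)c1 | intermediate
7 | 3,4-dihydroxybenzaldehyde | O=Cc1ccc(O)c(O)c1 | starting material
8 | 4-{[(1R,2R)-1-[4-(benzyloxy)-3-methoxyphenyl]-3-chloro-2-hydroxypropyl]oxy}-3-hydroxybenzaldehyde | ClC[C@H](O)[C@H](Oc1ccc(C=O)cc1O)c1ccc(OCc2ccccc2)c(OC)c1 | intermediate
9 | 4-{(R)-[4-(benzyloxy)-3-methoxyphenyl][(2S)-oxiran-2-yl]methoxy}-3-hydroxybenzaldehyde | COc1cc([C@@H](Oc2ccc(C=O)cc2O)[C@@H]2CO2)ccc1OCc1ccccc1 | intermediate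
10 | (2R,3R)-2-[4-(benzyloxy)-3-methoxyphenyl]-3-(hydroxymethyl)-2,3-dihydro-1,4-benzodioxine-6-carbaldehyde | COc1cc([C@H]2Oc3ccc(C=O)cc3O[C@@H]2CO)ccc1OCc1ccccc1 | intermediate
11 | 1-[2,4-bis(benzyloxy)-6-hydroxyphenyl]ethan-1-one | CC(=O)c1c(O)cc(OCc2ccccc2)cc1OCc1ccccc1 | starting material
12 | (E)-1-[2,4-bis(benzyloxy)-6-hydroxyphenyl]-3-{(2R,3R)-2-[4-(benzyloxy)-3-methoxyphenyl]-3-(hydroxymethyl)-2,3-dihydro-1,4-benzodioxin-6-yl}prop-2-en-1-one | COc1cc([C@H]2Oc3ccc(/C=C/C(=O)c4c(O)cc(OCc5ccccc5)cc4OCc4ccccc4)cc3O[C@@H]2CO)ccc1OCc1ccccc1 | intermediate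
13 | 5,7-bis(benzyloxy)-2-{(2R,3R)-2-[4-(benzyloxy)-3-methoxyphenyl]-3-(hydroxymethyl)-2,3-dihydro-1,4-benzodioxin-6-yl}-3-hydroxy-4H-chromen-4-one | COc1cc([C@H]2Oc3ccc(-c4oc5cc(OCc6ccccc6)cc(OCc6ccccc6)c5c(=O)c4O)cc3O[C@@H]2CO)ccc1OCc1ccccc1 | intermediate
14 | 3,5,7-trihydroxy-2-[(2R,3R)-2-(4-hydroxy-3-methoxyphenyl)-3-(hydroxymethyl)-2,3-dihydro-1,4-benzodioxin-6-yl]-4H-chromen-4-one | COc1cc([C@H]2Oc3ccc(-c4oc5cc(O)cc(O)c5c(=O)c4O)cc3O[C@@H]2CO)ccc1O | target

Total step count: 8
Longest linear sequence: 8 steps (1 to 3, 4, 5, 6, 10, 12, 13, 14)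

**Steps most likely to fail**

1. Step 5 (proposed new method). What may go wrong: the first phenoxide attack may take place at the CH2Cl carbon or come from the 3-oxygen of 7, the benzylic carbon may lose configuration through an ion-pair opening, or the second closure may run in the 7-membered mode. The fallback uses known reaction types only; it sets out from 5 and comes back at 10. The primary hydroxyl of 5 is silylated (TBDPSCl, imidazole, CH2Cl2) to the tert-butyldiphenylsilyl ether F1. The monopotassium salt of 7 (K2CO3, DMF, 60 °C), in which the hydroxyl para to the formyl group is the one ionized, opens F1 at the benzylic carbon with inversion to the hydroxy phenol F2. An intramolecular Mitsunobu etherification (PPh3, diisopropyl azodicarboxylate, THF, 0 °C to rt) then lets the free phenol displace the activated secondary hydroxyl with inversion. This forms the same ring bond in a 6-membered closure, with the primary oxygen blocked so that no 7-membered path exists, and gives the silyl-protected benzodioxane F3. Tetrabutylammonium fluoride in THF frees the hydroxymethyl group and gives 10.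

2. Step 4. What may go wrong: opening of the electron-rich benzylic oxirane by chloride or by the phosphonium species during chlorination, with loss of the epoxide or of configuration at the benzylic carbon. The fallback sets out from 5 and comes back at 9, and so at 10; no chlorinating agent meets the oxirane, because the leaving group is put on after the aryl ether is in place. The monopotassium salt of 7 (K2CO3, DMF, 60 °C) opens 5 at the benzylic carbon with inversion to the triol F4. The phenol alone is allylated (allyl bromide, K2CO3, acetone) to the allyl ether F5. The primary hydroxyl is tosylated selectively (TsCl, Et3N, Bu2SnO cat., CH2Cl2) to the monotosylate F6. K2CO3 in MeOH closes the hydroxy tosylate to the allyl-protected oxirane F7. Pd(PPh3)4 added to the same flask removes the allyl group, which gives oxirane 9 and from it 10 by the ring closure of step 5.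

3. Step 7. What may go wrong: with the 6'-benzyloxy group the phenoxide may close on the α-carbon in the 5-membered mode and give the aurone, or the oxidation may stop at the 3-hydroxyflavanone. The fallback sets out from 12 and comes back at 13. Oxidative cyclization with I2 (cat.) in DMSO at 120 °C gives the flavone F8. Epoxidation of its 2,3-double bond with dimethyldioxirane (acetone/CH2Cl2, 0 °C) gives the 2,3-epoxide F9, formed as both epoxide diastereomers. Catalytic p-toluenesulfonic acid in CH2Cl2 opens F9 to the flavonol 13.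

Further compounds
F1 | step 5 | tert-butyl({(2S,3S)-3-[4-(benzyloxy)-3-methoxyphenyl]oxiran-2-yl}methoxy)diphenylsilane | CC(C)(C)[Si](OC[C@@H]1O[C@H]1c1ccc(OCc2ccccc2)c(OC)c1)(c1ccccc1)c1ccccc1
F2 | step 5 | 4-{[(1R,2S)-1-[4-(benzyloxy)-3-methoxyphenyl]-3-[(tert-butyldiphenylsilyl)oxy]-2-hydroxypropyl]oxy}-3-hydroxybenzaldehyde | CC(C)(C)[Si](OC[C@H](O)[C@H](Oc1ccc(C=O)cc1O)c1ccc(OCc2ccccc2)c(OC)c1)(c1ccccc1)c1ccccc1
F3 | step 5 | (2R,3R)-2-[4-(benzyloxy)-3-methoxyphenyl]-3-{[(tert-butyldiphenylsilyl)oxy]methyl}-2,3-dihydro-1,4-benzodioxine-6-carbaldehyde | COc1cc([C@H]2Oc3ccc(C=O)cc3O[C@@H]2CO[Si](c4ccccc4)(c4ccccc4)C(C)(C)C)ccc1OCc1ccccc1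
F4 | step 4 | 4-{[(1R,2S)-1-[4-(benzyloxy)-3-methoxyphenyl]-2,3-dihydroxypropyl]oxy}-3-hydroxybenzaldehyde | OC[C@H](O)[C@H](Oc1ccc(C=O)cc1O)c1ccc(OCc2ccccc2)c(OC)c1
F5 | step 4 | 3-(allyloxy)-4-{[(1R,2S)-1-[4-(benzyloxy)-3-methoxyphenyl]-2,3-dihydroxypropyl]oxy}benzaldehyde | OC[C@H](O)[C@H](Oc1ccc(C=O)cc1OCC=C)c1ccc(OCc2ccccc2)c(OC)c1
F6 | step 4 | (2S,3R)-3-[2-(allyloxy)-4-formylphenoxy]-3-[4-(benzyloxy)-3-methoxyphenyl]-2-hydroxypropyl 4-methylbenzenesulfonate | Cc1ccc(cc1)S(=O)(=O)OC[C@H](O)[C@H](Oc1ccc(C=O)cc1OCC=C)c1ccc(OCc2ccccc2)c(OC)c1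
F7 | step 4 | 3-(allyloxy)-4-{(R)-[4-(benzyloxy)-3-methoxyphenyl][(2S)-oxiran-2-yl]methoxy}benzaldehyde | COc1cc([C@@H](Oc2ccc(C=O)cc2OCC=C)[C@@H]2CO2)ccc1OCc1ccccc1
F8 | step 7 | 5,7-bis(benzyloxy)-2-{(2R,3R)-2-[4-(benzyloxy)-3-methoxyphenyl]-3-(hydroxymethyl)-2,3-dihydro-1,4-benzodioxin-6-yl}-4H-chromen-4-one | COc1cc([C@H]2Oc3ccc(-c4cc(=O)c5c(OCc6ccccc6)cc(OCc6ccccc6)cc5o4)cc3O[C@@H]2CO)ccc1OCc1ccccc1
F9 | step 7 | 5,7-bis(benzyloxy)-2-{(2R,3R)-2-[4-(benzyloxy)-3-methoxyphenyl]-3-(hydroxymethyl)-2,3-dihydro-1,4-benzodioxin-6-yl}-2,3-epoxy-2,3-dihydro-4H-chromen-4-one (both epoxide diastereomers) | COc1cc([C@H]2Oc3ccc(C45OC4C(=O)c4c(OCc6ccccc6)cc(OCc6ccccc6)cc4O5)cc3O[C@@H]2CO)ccc1OCc1ccccc1
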